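The benzoquinone ring (C1=O, C2–OH, C3–hexadecyl, C4=O, C5–OMe, C6–H) is disconnected at C5–C6 and C1–C2. C6–C1, the only ring C–H next to an oxygenated carbon, has the polarity of ethoxyacetylene. C2–C3–C4–C5 comes from a squarate-derived cyclobutenone in which a temporary C2–C5 bond ties the ends together. Heating the two (Danheiser benzannulation: 4π opening, ketene [2+2], 4π opening, 6π closure) inserts the alkyne into that bond. The product is a pentasubstituted phenol whose single free OH sits on C5, ready for methylation. Four differentiated oxygens (OMe, OMOM, OiPr, OEt) then permit regiocontrolled oxidation to the C1/C4 quinone and release of C2–OH.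

Key step: step 4

Remark on the chemistry: the target has no stereocentre and no stereogenic double bond, so it is achiral and no enantiomer has to be chosen. The stereocentres of the four-membered-ring intermediates are carried as racemates and disappear on aromatisation. Atom numbers C1–C6 used below are those of the target quinone ring.

Step 1
Reactants: 1 diisopropyl squarate (3,4-diisopropoxycyclobut-3-ene-1,2-dione)
Product: 2 (±)-4-hydroxy-2,3-diisopropoxycyclobut-2-en-1-one
Conditions: LiAlH(OtBu)3 (1.1 equiv), THF, −78 → −20 °C; cold H2O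
Reagents that add atoms: none
Why: Chemoselective 1,2-hydride reduction of one squarate carbonyl by a bulky, mild aluminium hydride; the remaining carbonyl is a doubly donor-substituted vinylogous carbonate that should resist a second reduction, a neutral quench avoids hydrolysis to the semisquarate, and the new stereocentre is racemic and is erased in step 4.

Step 2
Reactants: 2 (±)-4-hydroxy-2,3-diisopropoxycyclobut-2-en-1-one
Product: 3 (±)-2,3-diisopropoxy-4-(methoxymethoxy)cyclobut-2-en-1-one
Conditions: MOMCl, iPr2NEt, CH2Cl2, 0 °C → rt
Reagents that add atoms: chloromethyl methyl ether (MOMCl), COCCl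
Why: O-alkylation (acetal formation) under mild amine base; the hydroxyl must be capped because a free 4-hydroxycyclobutenone would be diverted to a butenolide on heating, and MOM is chosen because it cannot migrate to a neighbouring phenoxide in step 5.

Step 3
Reactants: 3 (±)-2,3-diisopropoxy-4-(methoxymethoxy)cyclobut-2-en-1-one; 4 1-bromohexadecane
Product: 8 (±)-3-hexadecyl-2-isopropoxy-4-(methoxymethoxy)cyclobut-2-en-1-one, via hexadecylmagnesium bromide 5 (not isolated), via bromomagnesium alkoxide of the 1,2-adduct 6 (not isolated), via tertiary allylic trifluoroacetate 7 (not isolated)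
Conditions: 4, Mg, THF, reflux; added to 3, THF, −78 °C; (CF3CO)2O, −78 °C; H2O, −78 °C → rt
Reagents that add atoms: water, O
Why: Grignard 1,2-addition to the only carbonyl followed by a Stork–Danheiser-type alkylative carbonyl transposition: the tertiary trifluoroacetate ionises to an isopropoxy-stabilised allyl cation, water adds and isopropanol leaves; the ring C–H cannot be enolised because the enolate would be an antiaromatic cyclobutadienolate, and a stray conjugate addition–elimination would give the same constitution 8.

Step 4
Reactants: 8 (±)-3-hexadecyl-2-isopropoxy-4-(methoxymethoxy)cyclobut-2-en-1-one; 9 ethoxyacetylene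
Product: 14 5-ethoxy-3-hexadecyl-4-isopropoxy-2-(methoxymethoxy)phenol, via vinylketene 10 (not isolated), via 4-alkenylcyclobutenone 11 (not isolated), via dienylketene 12 (not isolated), via cyclohexa-2,4-dienone 13 (not isolated)
Conditions: 9 (3 equiv, solution in hexanes), toluene, sealed tube, 80 °C; excess 9 vented, then 110 °C
Reagents that add atoms: none
Why: Danheiser benzannulation, a four-stage pericyclic cascade: conrotatory 4π opening of 8 (C4–C5 bond, the OMOM donor turning outward) gives vinylketene 10, whose electrophilic ketene carbon C5 is attacked by the nucleophilic terminal CH of ethoxyacetylene in a regioselective [2+2] cycloaddition that makes C5–C6 and C1–C2 together and closes the temporary four-membered ring of 11. Compound 11 is a 4-alkoxy-4-alkenylcyclobutenone of the Moore–Liebeskind type, so its 4π opening cleaves the temporary C2–C5 bond with the isopropoxy group turning outward and the alkenyl group inward, which places the enol-ether terminus C4 next to the ketene in 12. The six-membered ring is closed by a disrotatory 6π electrocyclisation (C4–C5 re-formed) to dienone 13, and enolisation to phenol 14 makes the sequence irreversible. No stereocentre survives, since those of 8, 11 and 13 are transient and racemic. The selectivity needed is the orientation of the alkyne, secured by the matched polarity of the ynol ether (C6 nucleophilic) and the ketene carbonyl carbon (C5 electrophilic). Capture of 10 before dimerisation or acylation of the product phenol is also needed, and should be secured by excess alkyne and by running the first stage at 80 °C, below the retro-ene fragmentation of ethoxyacetylene.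

Step 5
Reactants: 14 5-ethoxy-3-hexadecyl-4-isopropoxy-2-(methoxymethoxy)phenol
Product: 15 1-ethoxy-3-hexadecyl-2-isopropoxy-5-methoxy-4-(methoxymethoxy)benzene
Conditions: MeI, K2CO3, acetone, reflux, Ar
Reagents that add atoms: iodomethane, CI
Why: Williamson ether synthesis on the only free phenol, which sits on C5 because it derives from the ketene carbonyl; the neighbouring MOM acetal cannot migrate to the phenoxide as a silyl group could.

Step 6
Reactants: 15 1-ethoxy-3-hexadecyl-2-isopropoxy-5-methoxy-4-(methoxymethoxy)benzene
Product: 16 4-ethoxy-2-hexadecyl-3-isopropoxy-6-methoxyphenol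
Conditions: conc. HCl (cat.), MeOH–THF, 50 °C, Ar
Reagents that add atoms: none
Why: Acid-catalysed transacetalisation cleaves only the aryl MOM acetal, the methyl, ethyl and isopropyl aryl ethers being inert to dilute methanolic acid, and unmasks the C4 phenol para to the ethoxy group.

Step 7
Reactants: 16 4-ethoxy-2-hexadecyl-3-isopropoxy-6-methoxyphenol
Product: 18 3-hexadecyl-2-isopropoxy-5-methoxy-1,4-benzoquinone, via quinone hemiketal 17 (not isolated)
Conditions: PhI(OAc)2 (1.1 equiv), MeCN–THF–H2O, 0 °C
Reagents that add atoms: water, O
Why: Hypervalent-iodine oxidative dealkylation of a 4-alkoxyphenol: two-electron oxidation of the single free phenol (C4–OH) gives a cation best stabilised at the para carbon C1 by the ethoxy group, water adds there and hemiketal 17 loses ethanol, so the carbonyl pair is fixed at C1/C4 while the C2 and C5 ethers stay.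

Step 8
Reactants: 18 3-hexadecyl-2-isopropoxy-5-methoxy-1,4-benzoquinone
Product: 20 3-hexadecyl-2-hydroxy-5-methoxy-1,4-benzoquinone (target), via dichloroboryl ether 19 (not isolated)
Conditions: BCl3 (1.2 equiv), CH2Cl2, −78 → −20 °C; H2O
Reagents that add atoms: none
Why: Lewis-acid ether cleavage: BCl3 chelated between C1=O and the C2 oxygen should remove the secondary isopropyl group by an SN1-like pathway much faster than the methyl group at C5, and hydrolysis of 19 releases the vinylogous acid.

Compound list
1 | diisopropyl squarate (3,4-diisopropoxycyclobut-3-ene-1,2-dione) | CC(C)OC1=C(OC(C)C)C(=O)C1=O | starting material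
2 | (±)-4-hydroxy-2,3-diisopropoxycyclobut-2-en-1-one | CC(C)OC1=C(OC(C)C)C(=O)C1O | intermediate
3 | (±)-2,3-diisopropoxy-4-(methoxymethoxy)cyclobut-2-en-1-one | CC(C)OC1=C(OC(C)C)C(=O)C1OCOC | intermediate
4 | 1-bromohexadecane | CCCCCCCCCCCCCCCCBr | starting material
5 | hexadecylmagnesium bromide | CCCCCCCCCCCCCCCC[Mg]Br | intermediate
6 | bromomagnesium 1-hexadecyl-2,3-diisopropoxy-4-(methoxymethoxy)cyclobut-2-en-1-olate (racemic, diastereomer mixture) | CCCCCCCCCCCCCCCCC1(O[Mg]Br)C(OC(C)C)=C(OC(C)C)C1OCOC | intermediate
7 | 1-hexadecyl-2,3-diisopropoxy-4-(methoxymethoxy)cyclobut-2-en-1-yl trifluoroacetate (racemic, diastereomer mixture) | CCCCCCCCCCCCCCCCC1(OC(=O)C(F)(F)F)C(OC(C)C)=C(OC(C)C)C1OCOC | intermediate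
8 | (±)-3-hexadecyl-2-isopropoxy-4-(methoxymethoxy)cyclobut-2-en-1-one | CCCCCCCCCCCCCCCCC1=C(OC(C)C)C(=O)C1OCOC | intermediate
9 | ethoxyacetylene (ethoxyethyne) | CCOC#C | starting material
10 | vinylketene, (E)-2-isopropoxy-3-[(methoxymethoxy)methylidene]nonadec-1-en-1-one | CCCCCCCCCCCCCCCC/C(C(OC(C)C)=C=O)=C\OCOC | intermediate
11 | (±)-3-ethoxy-4-isopropoxy-4-[(E)-1-(methoxymethoxy)octadec-1-en-2-yl]cyclobut-2-en-1-one | CCCCCCCCCCCCCCCC/C(=C\OCOC)C1(OC(C)C)C(=O)C=C1OCC | intermediate
12 | dienylketene, (3Z)-3-ethoxy-4-isopropoxy-5-[(E)-(methoxymethoxy)methylidene]henicosa-1,3-dien-1-one | CCCCCCCCCCCCCCCC/C(=C\OCOC)/C(OC(C)C)=C(OCC)\C=C=O | intermediate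
13 | (±)-3-ethoxy-5-hexadecyl-4-isopropoxy-6-(methoxymethoxy)cyclohexa-2,4-dien-1-one | CCCCCCCCCCCCCCCCC1=C(OC(C)C)C(OCC)=CC(=O)C1OCOC | intermediate
14 | 5-ethoxy-3-hexadecyl-4-isopropoxy-2-(methoxymethoxy)phenol | CCCCCCCCCCCCCCCCc1c(OC(C)C)c(OCC)cc(O)c1OCOC | intermediate
15 | 1-ethoxy-3-hexadecyl-2-isopropoxy-5-methoxy-4-(methoxymethoxy)benzene | CCCCCCCCCCCCCCCCc1c(OC(C)C)c(OCC)cc(OC)c1OCOC | intermediate
16 | 4-ethoxy-2-hexadecyl-3-isopropoxy-6-methoxyphenol | CCCCCCCCCCCCCCCCc1c(OC(C)C)c(OCC)cc(OC)c1O | intermediate
17 | (±)-4-ethoxy-2-hexadecyl-4-hydroxy-3-isopropoxy-6-methoxycyclohexa-2,5-dien-1-one | CCCCCCCCCCCCCCCCC1=C(OC(C)C)C(O)(OCC)C=C(OC)C1=O | intermediate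
18 | 3-hexadecyl-2-isopropoxy-5-methoxy-1,4-benzoquinone | CCCCCCCCCCCCCCCCC1=C(OC(C)C)C(=O)C=C(OC)C1=O | intermediate
19 | 2-(dichloroboryloxy)-3-hexadecyl-5-methoxy-1,4-benzoquinone | CCCCCCCCCCCCCCCCC1=C(OB(Cl)Cl)C(=O)C=C(OC)C1=O | intermediate
20 | 3-hexadecyl-2-hydroxy-5-methoxy-1,4-benzoquinone | CCCCCCCCCCCCCCCCC1=C(O)C(=O)C=C(OC)C1=O | target

Total step count: 8. Longest linear sequence: 8 steps (1 → 20).

Steps most likely to fail

Step 4. Trapping of the donor-substituted vinylketene by the alkyne may be too slow. Reversible ring closure, ketene dimerisation, acylation of the product phenol by ketene intermediates and retro-ene loss of ethylene from the alkyne could then take over.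
- The fallback builds the ring stepwise. It sets out from 1 (with Grignard reagent 5 made from 4 as in step 3) and comes back at 18.
- Addition of 5 to 1 in THF at −78 °C, then trifluoroacetic anhydride and water, should give 3-hexadecyl-4-isopropoxycyclobut-3-ene-1,2-dione F1.
- Lithium methoxyacetylide F2, generated from chloroacetaldehyde dimethyl acetal with three equivalents of LiNEt2, should add to the more electrophilic carbonyl, the one next to C–OiPr that is not part of the vinylogous ester. This gives (±)-2-hexadecyl-4-hydroxy-3-isopropoxy-4-(methoxyethynyl)cyclobut-2-en-1-one F3.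
- Thermolysis in refluxing toluene (Moore rearrangement) proceeds by 4π opening with OH outward and alkynyl inward, closure of the enynylketene, and hydrogen transfer. It should deliver 18, which continues through step 8.

Step 8. Discrimination between the two vinylogous ester alkyl groups may be lost, with concurrent demethylation at C5.
- The fallback gives up the discrimination on purpose and restores it afterwards. It sets out from 18 and comes back at 20.
- Exhaustive dealkylation with excess BBr3 (CH2Cl2, −78 °C → rt, then water) should give 3-hexadecyl-2,5-dihydroxy-1,4-benzoquinone F4.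
- Acid-catalysed etherification (MeOH, cat. H2SO4, reflux) should then take place by addition–elimination only at the unhindered vinylogous acid flanked by C6–H. The hydroxyl next to the hexadecyl chain is shielded, so the product is 20.

Step 3. After ionisation of the trifluoroacetate, the cation may lose a proton from the α-CH2 of the chain and form an exocyclic alkylidene instead of being hydrolysed. The strongly basic alkyl Grignard reagent may also degrade the strained ketone.
- The fallback brings in the chain as an alkyne, which has no α-hydrogen next to the cation and is a milder nucleophile, and saturates it later. It sets out from 3 and comes back at 14.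
- Lithium hexadec-1-yn-1-ide F5 (1-hexadecyne, n-BuLi, THF, −78 °C) is added to 3. Trifluoroacetic anhydride and then water should give (±)-3-(hexadec-1-yn-1-yl)-2-isopropoxy-4-(methoxymethoxy)cyclobut-2-en-1-one F6.
- Benzannulation with 9 under the conditions of step 4 should give 5-ethoxy-3-(hexadec-1-yn-1-yl)-4-isopropoxy-2-(methoxymethoxy)phenol F7.
- Hydrogenation (H2, Pd/C, EtOAc) then gives 14.

Further compounds
F1 | step 4 | 3-hexadecyl-4-isopropoxycyclobut-3-ene-1,2-dione | CCCCCCCCCCCCCCCCC1=C(OC(C)C)C(=O)C1=O
F2 | step 4 | lithium methoxyacetylide | [Li]C#COC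
F3 | step 4 | (±)-2-hexadecyl-4-hydroxy-3-isopropoxy-4-(methoxyethynyl)cyclobut-2-en-1-one | CCCCCCCCCCCCCCCCC1=C(OC(C)C)C(O)(C#COC)C1=O
F4 | step 8 | 3-hexadecyl-2,5-dihydroxy-1,4-benzoquinone | CCCCCCCCCCCCCCCCC1=C(O)C(=O)C=C(O)C1=O
F5 | step 3 | lithium hexadec-1-yn-1-ide | CCCCCCCCCCCCCCC#C[Li]
F6 | step 3 | (±)-3-(hexadec-1-yn-1-yl)-2-isopropoxy-4-(methoxymethoxy)cyclobut-2-en-1-one | CCCCCCCCCCCCCCC#CC1=C(OC(C)C)C(=O)C1OCOC
F7 | step 3 | 5-ethoxy-3-(hexadec-1-yn-1-yl)-4-isopropoxy-2-(methoxymethoxy)phenol | CCCCCCCCCCCCCCC#Cc1c(OC(C)C)c(OCC)cc(O)c1OCOC
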